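**Retrosynthetic overview** (macrolide numbering: C1 = lactone C=O, C3/C7 = oxane carbons, C13 = lactone carbinol)
1. The last C=C comes from a Still–Gennari olefination of a C5 phosphonoacetate with the oxazole aldehyde. The macrolactone is the last ring formed, by closing O13–C1 of a seco acid.
2. The 2,6-cis-oxane is formed before the macrolactone, from O3 and a C7 ketone by ketalisation and axial ionic reduction. The C7 ketone is the Nef product of a secondary nitroalkane.
3. Key bond C7–C8: the nitronate of a C1–C7 nitroalkane acts as an acyl-anion equivalent for C7. It is C-alkylated by the unactivated C8–C16 alkyl iodide under nickel catalysis. The nitroalkane is one step from the bulk atorvastatin amine, which supplies C3 and C5.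
4. The C8–C16 iodide comes from a one-flask silyl-dithiane linchpin coupling (epoxide, Brook shift, alkyl bromide), which brings in C13 and C9. Evans–Tishchenko reduction then sets C11, followed by O-methylation.
5. The oxazole is made separately and first (Bredereck synthesis). Its Z-alkenyl arm is attached by C2-zincation and stereoretentive Negishi coupling.

Assumption: the SMILES is binding (CIP analysis gives 3R,5R,7R,9S,11R,13R, with C11/C13 anti and the C5 ester axial); bis(2,2,2-trifluoroethyl)phosphonoacetic acid is taken as a catalogue reagent.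

**Step 1**
Reactants: 1 (R)-3-bromo-2-methylpropan-1-ol
Product: 2 (R)-1-bromo-3-chloro-2-methylpropane
Conditions: PPh3, CCl4, CH2Cl2, 0 → 23 °C
Reagents that add atoms: carbon tetrachloride, ClC(Cl)(Cl)Cl
Why: Appel chlorination acts only at the primary C–O carbon under almost halide-free conditions, so the future C9 centre is untouched, Br/Cl scrambling is avoided, and the product carries two leaving groups of graded reactivity.

**Step 2**
Reactants: 3 2-(tert-butyldimethylsilyl)-1,3-dithiane; 4 (R)-2-propyloxirane; 2 (R)-1-bromo-3-chloro-2-methylpropane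
Product: 8 2-[(2R)-2-(tert-butyldimethylsilyloxy)pentyl]-2-[(2S)-3-chloro-2-methylpropyl]-1,3-dithiane, via lithiated silyl dithiane 5 (not isolated), via lithium alkoxide adduct 6 (not isolated), via Brook-shifted lithiodithiane 7 (not isolated)
Conditions: 3, t-BuLi, Et2O, −78 → −45 °C; 4, −78 → −25 °C; then 2, HMPA–THF, −78 → 0 °C
Reagents that add atoms: none
Why: In this silyl-dithiane linchpin coupling (anion relay chemistry), 5 opens the epoxide at its CH2 terminus with retention at C13, HMPA triggers the 1,4-Brook shift that silylates O13 and regenerates a C11 dithiane anion, and that anion displaces only the bromide of 2, leaving no carbanion that could attack the chloride.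

**Step 3**
Reactants: 8 dialkyl dithiane
Product: 10 (2S,6R)-1-chloro-6-hydroxy-2-methylnonan-4-one, via silyloxy ketone 9 (not isolated)
Conditions: PhI(O2CCF3)2, MeCN–H2O 9:1, 0 °C; then 48% aq HF, 23 °C
Reagents that add atoms: water, O
Why: Oxidative dithiane hydrolysis with hypervalent iodine is followed by HF desilylation in the same aqueous acetonitrile, and because no base is present the β-oxy ketone does not eliminate and C9/C13 are untouched.

**Step 4**
Reactants: 10 β-hydroxy ketone
Product: 11 (4R,6R,8S)-9-chloro-6-hydroxy-8-methylnonan-4-yl acetate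
Conditions: SmI2 (20 mol %), MeCHO (8 equiv), THF, −10 °C
Reagents that add atoms: acetaldehyde, CC=O
Why: In the Evans–Tishchenko reduction the samarium-bound hemiacetal of O13 and acetaldehyde delivers hydride intramolecularly through a chair, which sets C11 1,3-anti to C13 (11R, typically >95:5) and leaves only O11 free.

**Step 5**
Reactants: 11 hydroxy acetate
Product: 12 (4R,6R,8S)-9-chloro-6-methoxy-8-methylnonan-4-yl acetate
Conditions: Me3OBF4, Proton-sponge, 4 Å MS, CH2Cl2, 23 °C
Reagents that add atoms: trimethyloxonium tetrafluoroborate, C[O+](C)C.F[B-](F)(F)F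
Why: Meerwein-salt O-methylation under non-nucleophilic, nearly neutral conditions avoids 1,3-acetyl migration, and no stereocentre is touched.

**Step 6**
Reactants: 12 chloride
Product: 13 (4R,6R,8S)-9-iodo-6-methoxy-8-methylnonan-4-yl acetate
Conditions: NaI (5 equiv), 2-butanone, 80 °C
Reagents that add atoms: sodium iodide, [Na+].[I-]
Why: Finkelstein exchange is an SN2 reaction at the primary, non-stereogenic C8 and is driven by precipitation of NaCl.

**Step 7**
Reactants: 14 tert-butyl 2-[(4R,6R)-6-(2-aminoethyl)-2,2-dimethyl-1,3-dioxan-4-yl]acetate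
Product: 15 tert-butyl 2-[(4R,6R)-2,2-dimethyl-6-(2-nitroethyl)-1,3-dioxan-4-yl]acetate
Conditions: DMDO (4 equiv, ca. 0.08 M in acetone), 0 → 23 °C, dark; amine added to the oxidant
Reagents that add atoms: dimethyldioxirane, CC1(C)OO1
Why: Dioxirane oxidation takes a primary aliphatic amine to the nitroalkane under neutral conditions that spare the acetonide and tert-butyl ester, and the syn C3/C5 centres (both R) are bought in.

**Step 8 (key step)**
Reactants: 15 C1–C7 nitroalkane (1.5 equiv); 13 C8–C16 iodide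
Product: 17 tert-butyl 2-{(4R,6R)-6-[(4R,6R,8R)-8-acetoxy-6-methoxy-4-methyl-2-nitroundecyl]-2,2-dimethyl-1,3-dioxan-4-yl}acetate (about 1:1 at the nitro carbon C7), via potassium nitronate 16 (not isolated)
Conditions: KOt-Bu (1.2 equiv), NiBr2·diglyme (10 mol %), bathocuproine (12 mol %), Et2Zn (20 mol %), 1,4-dioxane, 40 °C
Reagents that add atoms: none
Why: In this nickel-catalysed C-alkylation of a nitroalkane with an unactivated alkyl iodide, low-valent nickel abstracts iodine from 13 and the C8 radical is captured at a nickel nitronate, so the C7 acyl-anion equivalent gives C- rather than O-alkylation at a basicity that spares both esters; C9 lies β to the radical and is untouched, and the new C7 centre is erased in step 9.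

**Step 9**
Reactants: 17 secondary nitroalkane
Product: 19 tert-butyl 2-{(4R,6S)-6-[(4S,6R,8R)-8-hydroxy-6-methoxy-4-methyl-2-oxoundecyl]-2,2-dimethyl-1,3-dioxan-4-yl}acetate, via deacetylated potassium nitronate 18 (not isolated)
Conditions: K2CO3 (3 equiv), MeOH, 23 °C; then DMDO (1.2 equiv, acetone), 0 °C, 10 min; pH 7 buffer
Reagents that add atoms: dimethyldioxirane, CC1(C)OO1
Why: Carbonate in methanol removes the acetate (Zemplén-type transesterification) and forms the nitronate, whose C=N bond is cleaved by oxygen transfer (oxidative Nef reaction) to unmask the C7 ketone without strong acid, and prompt buffering prevents β-elimination of O5.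

**Step 10**
Reactants: 19 keto acetonide
Product: 22 2-{(2R,4R,6R)-4-hydroxy-6-[(2S,4R,6R)-6-hydroxy-4-methoxy-2-methylnonyl]oxan-2-yl}acetic acid, via cyclic methyl ketal 20 (not isolated), via oxane tert-butyl ester 21 (not isolated)
Conditions: CSA (10 mol %), MeOH, 23 °C; concentrate; Et3SiH (6 equiv), TFA–CH2Cl2 1:4, −30 → 23 °C; aq NaHCO3 work-up, then acidify
Reagents that add atoms: none
Why: Acid methanolysis of the acetonide lets O3 close onto C7 as a six-ring ketal, Kishi-type ionic reduction delivers hydride axially to the ionised ketal so the C8 chain becomes equatorial (2,6-cis, 7R), and on warming the same TFA cleaves the tert-butyl ester only after ring closure, when O5 is trans to the C3 side chain and cannot form a δ-lactone.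

**Step 11**
Reactants: 22 dihydroxy seco acid
Product: 24 (1R,5R,7R,9S,11R,13R)-13-hydroxy-7-methoxy-9-methyl-5-propyl-4,15-dioxabicyclo[9.3.1]pentadecan-3-one, via mixed anhydride 23 (not isolated)
Conditions: 2,4,6-trichlorobenzoyl chloride, Et3N, THF, 23 °C; then slow addition to DMAP, toluene, 80 °C (1 mM)
Reagents that add atoms: none
Why: In this Yamaguchi macrolactonisation only O13 can reach the activated C1 intramolecularly, because the axial O5 is trans to the C3 side chain, so high dilution selects the 14-membered lactone with retention at C13 and no protecting group on O5.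

**Step 12**
Reactants: 24 macrolactone alcohol; 25 2-[bis(2,2,2-trifluoroethoxy)phosphoryl]acetic acid
Product: 26 (1R,5R,7R,9S,11R,13R)-7-methoxy-9-methyl-3-oxo-5-propyl-4,15-dioxabicyclo[9.3.1]pentadecan-13-yl 2-[bis(2,2,2-trifluoroethoxy)phosphoryl]acetate
Conditions: 25 (2 equiv), EDC·HCl, HOBt, CH2Cl2, 23 °C
Reagents that add atoms: none
Why: Carbodiimide esterification at oxygen keeps the already correct axial C5 configuration, so no Mitsunobu inversion is needed.

**Step 13**
Reactants: 27 (Z)-1,3-dichloropropene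
Product: 29 methyl N-[(Z)-3-chloroprop-2-enyl]carbamate, via chloroallyl isocyanate 28 (not isolated)
Conditions: KOCN, MeOH (3 equiv), DMF, 90 °C
Reagents that add atoms: potassium cyanate, [K+].[O-]C#N; methanol, CO
Why: Cyanate displaces only the allylic chloride by SN2 and methanol traps the isocyanate as the carbamate, while the inert vinyl chloride keeps its Z geometry.

**Step 14**
Reactants: 30 methyl 5-bromo-4-oxopentanoate; 31 formamide
Product: 32 methyl 3-(1,3-oxazol-4-yl)propanoate
Conditions: neat HCONH2 (10 equiv), 110 °C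
Reagents that add atoms: none
Why: In the Bredereck oxazole synthesis the amide oxygen alkylates the CH2Br carbon and nitrogen condenses with the ketone, which places the ester chain at C4 and leaves C2–H free.

**Step 15**
Reactants: 32 oxazole ester (1.4 equiv); 29 (Z)-chloroallyl carbamate
Product: 34 methyl 3-{2-[(1Z)-3-(methoxycarbonylamino)prop-1-enyl]-1,3-oxazol-4-yl}propanoate, via oxazol-2-ylzinc chloride 33 (not isolated)
Conditions: TMPZnCl·LiCl (1.5 equiv), THF, 25 °C; then 29, Pd(Pt-Bu3)2 (3 mol %), THF–NMP, 60 °C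
Reagents that add atoms: none
Why: The amide-zinc base metalates the most acidic C2–H, tolerates the ester and does not open the ring, and Negishi coupling of the alkenyl chloride proceeds with retention, so the Z-alkene is transferred intact.

**Step 16**
Reactants: 34 ester
Product: 35 methyl N-{(2Z)-3-[4-(3-oxopropyl)-1,3-oxazol-2-yl]prop-2-enyl}carbamate
Conditions: DIBAL-H (2.2 equiv), CH2Cl2, −78 °C; Rochelle salt
Reagents that add atoms: none
Why: Partial ester reduction stops at the stable tetrahedral aluminate at −78 °C, with one equivalent consumed by N–H and the carbamate and oxazole inert.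

**Step 17**
Reactants: 26 macrolide phosphonoacetate; 35 oxazole aldehyde
Product: 37 target as drawn in the SMILES, via potassium phosphonate anion 36 (not isolated)
Conditions: KHMDS (1.0 equiv), 18-crown-6, THF, −78 °C; then 35, −78 °C
Reagents that add atoms: none
Why: In the Still–Gennari olefination the trifluoroethyl phosphonate with a dissociated potassium counter-ion eliminates under kinetic control to give the (Z)-enoate, and the phosphonoacetate CH2 is far more acidic than the lactone C2–H or the carbamate N–H.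

**Compound list**
1 | (R)-3-bromo-2-methylpropan-1-ol | BrC[C@H](C)CO | starting material
2 | (R)-1-bromo-3-chloro-2-methylpropane | BrC[C@H](C)CCl | intermediate
3 | 2-(tert-butyldimethylsilyl)-1,3-dithiane | CC(C)(C)[Si](C)(C)C1SCCCS1 | starting material
4 | (R)-2-propyloxirane | CCC[C@@H]1CO1 | starting material
5 | 2-lithio-2-(tert-butyldimethylsilyl)-1,3-dithiane | [Li]C1([Si](C)(C)C(C)(C)C)SCCCS1 | intermediate
6 | lithium (2R)-1-[2-(tert-butyldimethylsilyl)-1,3-dithian-2-yl]pentan-2-olate | CCC[C@@H]([O-])CC1([Si](C)(C)C(C)(C)C)SCCCS1.[Li+] | intermediate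
7 | 2-lithio-2-[(2R)-2-(tert-butyldimethylsilyloxy)pentyl]-1,3-dithiane | CCC[C@@H](O[Si](C)(C)C(C)(C)C)CC1([Li])SCCCS1 | intermediate
8 | 2-[(2R)-2-(tert-butyldimethylsilyloxy)pentyl]-2-[(2S)-3-chloro-2-methylpropyl]-1,3-dithiane | CCC[C@@H](O[Si](C)(C)C(C)(C)C)CC1(C[C@H](C)CCl)SCCCS1 | intermediate
9 | (2S,6R)-6-(tert-butyldimethylsilyloxy)-1-chloro-2-methylnonan-4-one | CCC[C@@H](O[Si](C)(C)C(C)(C)C)CC(=O)C[C@H](C)CCl | intermediate
10 | (2S,6R)-1-chloro-6-hydroxy-2-methylnonan-4-one | CCC[C@@H](O)CC(=O)C[C@H](C)CCl | intermediate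
11 | (4R,6R,8S)-9-chloro-6-hydroxy-8-methylnonan-4-yl acetate | CCC[C@@H](OC(C)=O)C[C@H](O)C[C@H](C)CCl | intermediate
12 | (4R,6R,8S)-9-chloro-6-methoxy-8-methylnonan-4-yl acetate | CCC[C@@H](OC(C)=O)C[C@H](OC)C[C@H](C)CCl | intermediate
13 | (4R,6R,8S)-9-iodo-6-methoxy-8-methylnonan-4-yl acetate | CCC[C@@H](OC(C)=O)C[C@H](OC)C[C@H](C)CI | intermediate
14 | tert-butyl 2-[(4R,6R)-6-(2-aminoethyl)-2,2-dimethyl-1,3-dioxan-4-yl]acetate | NCC[C@@H]1C[C@H](CC(=O)OC(C)(C)C)OC(C)(C)O1 | starting material
15 | tert-butyl 2-[(4R,6R)-2,2-dimethyl-6-(2-nitroethyl)-1,3-dioxan-4-yl]acetate | O=[N+]([O-])CC[C@@H]1C[C@H](CC(=O)OC(C)(C)C)OC(C)(C)O1 | intermediate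
16 | potassium nitronate of 15 | [K+].[O-][N+]([O-])=CC[C@@H]1C[C@H](CC(=O)OC(C)(C)C)OC(C)(C)O1 | intermediate
17 | tert-butyl 2-{(4R,6R)-6-[(4R,6R,8R)-8-acetoxy-6-methoxy-4-methyl-2-nitroundecyl]-2,2-dimethyl-1,3-dioxan-4-yl}acetate (C7 epimers) | CCC[C@@H](OC(C)=O)C[C@H](OC)C[C@H](C)CC(C[C@@H]1C[C@H](CC(=O)OC(C)(C)C)OC(C)(C)O1)[N+](=O)[O-] | intermediate
18 | potassium nitronate of the O13-deacetylated form of 17 | CCC[C@@H](O)C[C@H](OC)C[C@H](C)CC(C[C@@H]1C[C@H](CC(=O)OC(C)(C)C)OC(C)(C)O1)=[N+]([O-])[O-].[K+] | intermediate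
19 | tert-butyl 2-{(4R,6S)-6-[(4S,6R,8R)-8-hydroxy-6-methoxy-4-methyl-2-oxoundecyl]-2,2-dimethyl-1,3-dioxan-4-yl}acetate | CCC[C@@H](O)C[C@H](OC)C[C@H](C)CC(=O)C[C@@H]1C[C@H](CC(=O)OC(C)(C)C)OC(C)(C)O1 | intermediate
20 | tert-butyl 2-{(2R,4S)-4-hydroxy-6-[(2S,4R,6R)-6-hydroxy-4-methoxy-2-methylnonyl]-6-methoxyoxan-2-yl}acetate (anomers) | CCC[C@@H](O)C[C@H](OC)C[C@H](C)CC1(OC)C[C@@H](O)C[C@H](CC(=O)OC(C)(C)C)O1 | intermediate
21 | tert-butyl 2-{(2R,4R,6R)-4-hydroxy-6-[(2S,4R,6R)-6-hydroxy-4-methoxy-2-methylnonyl]oxan-2-yl}acetate | CCC[C@@H](O)C[C@H](OC)C[C@H](C)C[C@@H]1C[C@@H](O)C[C@H](CC(=O)OC(C)(C)C)O1 | intermediate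
22 | 2-{(2R,4R,6R)-4-hydroxy-6-[(2S,4R,6R)-6-hydroxy-4-methoxy-2-methylnonyl]oxan-2-yl}acetic acid | CCC[C@@H](O)C[C@H](OC)C[C@H](C)C[C@@H]1C[C@@H](O)C[C@H](CC(=O)O)O1 | intermediate
23 | mixed anhydride of 22 and 2,4,6-trichlorobenzoic acid | CCC[C@@H](O)C[C@H](OC)C[C@H](C)C[C@@H]1C[C@@H](O)C[C@H](CC(=O)OC(=O)c2c(Cl)cc(Cl)cc2Cl)O1 | intermediate
24 | (1R,5R,7R,9S,11R,13R)-13-hydroxy-7-methoxy-9-methyl-5-propyl-4,15-dioxabicyclo[9.3.1]pentadecan-3-one | CCC[C@@H]1C[C@H](OC)C[C@H](C)C[C@@H]2C[C@@H](O)C[C@H](CC(=O)O1)O2 | intermediate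
25 | 2-[bis(2,2,2-trifluoroethoxy)phosphoryl]acetic acid | OC(=O)CP(=O)(OCC(F)(F)F)OCC(F)(F)F | starting material
26 | C5 bis(trifluoroethyl)phosphonoacetate of 24 | CCC[C@@H]1C[C@H](OC)C[C@H](C)C[C@@H]2C[C@@H](OC(=O)CP(=O)(OCC(F)(F)F)OCC(F)(F)F)C[C@H](CC(=O)O1)O2 | intermediate
27 | (Z)-1,3-dichloropropene | ClC/C=C\Cl | starting material
28 | (Z)-1-chloro-3-isocyanatoprop-1-ene | O=C=NC/C=C\Cl | intermediate
29 | methyl N-[(Z)-3-chloroprop-2-enyl]carbamate | COC(=O)NC/C=C\Cl | intermediate
30 | methyl 5-bromo-4-oxopentanoate | COC(=O)CCC(=O)CBr | starting material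
31 | formamide | NC=O | starting material
32 | methyl 3-(1,3-oxazol-4-yl)propanoate | COC(=O)CCc1cocn1 | intermediate
33 | [4-(3-methoxy-3-oxopropyl)-1,3-oxazol-2-yl]zinc chloride | COC(=O)CCc1coc([Zn]Cl)n1 | intermediate
34 | methyl 3-{2-[(1Z)-3-(methoxycarbonylamino)prop-1-enyl]-1,3-oxazol-4-yl}propanoate | COC(=O)CCc1coc(/C=C\CNC(=O)OC)n1 | intermediate
35 | methyl N-{(2Z)-3-[4-(3-oxopropyl)-1,3-oxazol-2-yl]prop-2-enyl}carbamate | O=CCCc1coc(/C=C\CNC(=O)OC)n1 | intermediate
36 | potassium carbanion of 26 | CCC[C@@H]1C[C@H](OC)C[C@H](C)C[C@@H]2C[C@@H](OC(=O)[CH-]P(=O)(OCC(F)(F)F)OCC(F)(F)F)C[C@H](CC(=O)O1)O2.[K+] | intermediate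
37 | (1R,5R,7R,9S,11R,13R)-7-methoxy-9-methyl-3-oxo-5-propyl-4,15-dioxabicyclo[9.3.1]pentadecan-13-yl (2Z)-5-{2-[(1Z)-3-(methoxycarbonylamino)prop-1-enyl]-1,3-oxazol-4-yl}pent-2-enoate | CCC[C@@H]1C[C@H](OC)C[C@H](C)C[C@@H]2C[C@@H](OC(=O)/C=C\CCc3coc(/C=C\CNC(=O)OC)n3)C[C@H](CC(=O)O1)O2 | target

**Step count**
- Total: 17 steps.
- Longest linear sequence: 12 steps (steps 1–6, 8–12 and 17, starting from 1).

**Three steps most likely to fail**

**Step 8.** The nickel-catalysed nitronate alkylation has not been tried on two densely oxygenated fragments. The likely failures are O-alkylation, reduction of the iodide, or hydrogen-atom transfer within the C8 radical.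
- The fallback keeps the nitronate as the C7 acyl-anion equivalent but makes the bond by polar nitroaldol chemistry. It sets out from 13 and 15 and comes back at 17.
- Iodide 13 is oxidised with Me3NO in DMSO at 23 °C to (4R,6R,8S)-6-methoxy-8-methyl-9-oxononan-4-yl acetate F1.
- A Henry addition of 15 to this aldehyde (catalytic i-Pr2NEt, THF, 0 °C, mild enough to spare the α-methyl centre) gives the C8-hydroxy nitro compound F2.
- Acetylation (Ac2O, catalytic DMAP) gives the β-nitro acetate F3.
- NaBH4 in EtOH at 0 °C eliminates acetate and reduces the nitroalkene as it forms, which delivers 17.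

**Step 11.** The ring is closed with O5 unprotected, so acylation of O5 between molecules could lead to oligomers.
- The fallback reverses the order of ring formation: the macrolactone is closed while O3 and O5 are still tied up in the acetonide. It sets out from 19 and comes back at 24, so it also bypasses step 10.
- TMSOTf/2,6-lutidine cleaves only the tert-butyl ester to give the keto acid acetonide F4.
- F4 has a single free hydroxyl (O13) and is closed under Yamaguchi conditions to the 14-membered keto lactone acetonide F5.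
- CSA in MeOH then gives the transannular bicyclic methyl ketal F6.
- Et3SiH/BF3·OEt2 at −40 °C reduces F6 axially to 24.

**Step 15.** The alkenyl chloride may add to palladium sluggishly, or the alkene may isomerise from Z to E at 60 °C.
- The fallback sets the Z geometry by alkyne semihydrogenation instead of stereoretentive coupling. It sets out from 32 and comes back at 34.
- Zinc reagent 33 is quenched with I2 to give methyl 3-(2-iodo-1,3-oxazol-4-yl)propanoate F7.
- Methyl prop-2-yn-1-ylcarbamate F8 is made from propargylamine and methyl chloroformate.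
- Sonogashira coupling of F7 with F8 (Pd(PPh3)2Cl2, CuI, Et3N) gives the alkynyl oxazole F9.
- H2 over Lindlar catalyst with quinoline gives 34.

**Further compounds**
F1 | step 8 | (4R,6R,8S)-6-methoxy-8-methyl-9-oxononan-4-yl acetate | CCC[C@@H](OC(C)=O)C[C@H](OC)C[C@H](C)C=O
F2 | step 8 | C8-hydroxy derivative of 17 (β-nitro alcohol, C7/C8 epimers) | CCC[C@@H](OC(C)=O)C[C@H](OC)C[C@H](C)C(O)C(C[C@@H]1C[C@H](CC(=O)OC(C)(C)C)OC(C)(C)O1)[N+](=O)[O-]
F3 | step 8 | C8-acetoxy derivative of 17 (β-nitro acetate, C7/C8 epimers) | CCC[C@@H](OC(C)=O)C[C@H](OC)C[C@H](C)C(OC(C)=O)C(C[C@@H]1C[C@H](CC(=O)OC(C)(C)C)OC(C)(C)O1)[N+](=O)[O-]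
F4 | step 11 | 2-{(4R,6S)-6-[(4S,6R,8R)-8-hydroxy-6-methoxy-4-methyl-2-oxoundecyl]-2,2-dimethyl-1,3-dioxan-4-yl}acetic acid | CCC[C@@H](O)C[C@H](OC)C[C@H](C)CC(=O)C[C@@H]1C[C@H](CC(=O)O)OC(C)(C)O1
F5 | step 11 | 14-membered C7-keto lactone carrying the C3/C5 acetonide | CCC[C@@H]1C[C@H](OC)C[C@H](C)CC(=O)C[C@@H]2C[C@H](CC(=O)O1)OC(C)(C)O2
F6 | step 11 | bicyclic C7 methyl ketal of the macrolactone (free C5-OH) | CCC[C@@H]1C[C@H](OC)C[C@H](C)CC2(OC)C[C@@H](O)C[C@H](CC(=O)O1)O2
F7 | step 15 | methyl 3-(2-iodo-1,3-oxazol-4-yl)propanoate | COC(=O)CCc1coc(I)n1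
F8 | step 15 | methyl prop-2-yn-1-ylcarbamate | C#CCNC(=O)OC
F9 | step 15 | methyl 3-{2-[3-(methoxycarbonylamino)prop-1-ynyl]-1,3-oxazol-4-yl}propanoate | COC(=O)CCc1coc(C#CCNC(=O)OC)n1
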